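(The runs are simulated with made-up constants, and the scatter is random.)

The four set-ups are to be ordered by one number read from the earlier runs, a number with time divided out of it.

| flask | substrate | reagent | other conformer | remark | time |
|---|---|---|---|---|---|
| Wednesday's | 22 mM | 0.90 equiv | 1 equiv | run made earlier |  |
| Monday's | 15 mM | 0.90 equiv | 1 equiv | run made earlier |  |
| Thursday's | 33 mM | 0.90 equiv | 1 equiv | run made earlier |  |
| south-west | 22 mM | 0.900 equiv | 1.00 equiv | a closed flask charged with all of it at once and left for 15 min | 15 min |
| east | 22 mM (fed, over 12.0 min) | 0.900 equiv | 1.00 equiv | a stirred flask in which substrate is dosed at a steady rate over 12.0 min without added volume, worked up at 15 min | 15 min |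
| north-east | 22 mM | 0.900 equiv | 1.00 equiv | one stirred flow tank at steady state, fed with the mixture as stated, mean residence time 15 min |  |
| north-west | 22 mM | 0.900 equiv (fed, over 12.0 min) | 1.00 equiv | all but reagent at the start; reagent goes in evenly over 12.0 min, the run ends at 15 min | 15 min |

| run | time / min | target / % | isomer of the product / % |
|---|---|---|---|
| Wednesday's | 0.667 | 6.8 | 34.0 |
| Wednesday's | 1.33 | 8.3 | 36.6 |
| Wednesday's | 2.50 | 7.5 | 36.6 |
| Wednesday's | 5.00 | 6.9 | 36.8 |
| Wednesday's | 10.0 | 8.8 | 37.5 |
| Monday's | 1.00 | 6.9 | 33.7 |
| Monday's | 3.00 | 8.0 | 36.7 |
| Monday's | 6.00 | 8.3 | 37.3 |
| Monday's | 8.00 | 8.2 | 37.0 |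
| Monday's | 12.0 | 7.8 | 37.3 |
| Thursday's | 2.50 | 7.5 | 36.7 |
| Thursday's | 5.00 | 8.1 | 36.2 |
| Thursday's | 8.00 | 7.6 | 37.5 |
| Thursday's | 10.0 | 8.7 | 37.6 |
| Thursday's | 12.0 | 8.0 | 37.9 |

(readings scatter by 0.5 percentage points)

- the stated concentrations are those of everything mixed, before any reaction; amounts are the same in each set-up
- the analysis behind the earlier runs scatters by 0.5 percentage points, standard deviation
- the feed brings no volume worth counting
- the earlier runs were made in a closed, stirred flask

- order of the set-ups by the share of target in all that became target or isomer of the product, at the outlet or at the end, highest first (south-west / east / north-east / north-west)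
- share of target in all that became target or isomer of the product, at the outlet or at the end, south-west
- share of target in all that became target or isomer of the product, at the outlet or at the end, east
- share of target in all that became target or isomer of the product, at the outlet or at the end, north-east
- share of target in all that became target or isomer of the product, at the outlet or at the end, north-west

Where does the reagent go? The last three readings of Monday's and Thursday's runs average 8.10% target and 37.4% isomer of the product. Together that is 45.5%, close to the 45.0% the charge of reagent can make, so reagent is the limiting reagent and the question is its split.

The split holds between 15 mM and 33 mM, so both steps read as first order in reagent and in their conformer. The rate of isomer of the product divided by the rate of target is then σ[other conformer]/[substrate], with neither time nor [reagent] in it. Integrated, σ is the logarithm of the fraction of other conformer untouched by reagent, 25.1%, over that of substrate, 83.8%. This gives 7.81 for the apparent selectivity factor, isomer of the product over target, a reading that carries the scatter and takes each conformer as consumed by reagent with no other loss and no turning into the other.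

What does that make of a flask? The share of target being made at a moment is [substrate]/([substrate]+σ[other conformer]). By this reckoning it is 11.3% at an equal charge and 29.9% where the closed flask stops taking reagent, and the accumulated share reads 17.8%.

So reagent should meet a mixture poor in other conformer. My own order follows. The north-east tank works at outlet composition, so it lands between 17.8% and 29.9%. North-west, with [reagent] absent from the ratio, stays level with south-west. East, with substrate arriving late, falls below 11.3%.

The forecast gives north-east > south-west > north-west > east, with 17.7% for south-west, 2.4% for east, 23.7% for north-east and 17.7% for north-west, holding that “both rates are first order in reagent”.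

The flask gives north-west > north-east > south-west > east: south-west 17.8%, east 9.59%, north-east 21.0%, north-west 24.3%.

    substrate ⇌ other conformer (K = 0.420, k = 0.00850 s⁻¹)
    substrate + reagent → target (k = 0.920 M⁻¹ s⁻¹)
    reagent + other conformer → isomer of the product (k = 9.50 M⁻¹ s⁻¹)
    2 other conformer → homo dimer (k = 0.690 M⁻¹ s⁻¹)
    reagent ⇌ dormant form (K = 0.700, k = 0.330 s⁻¹)

North-west stands 6.5 percentage points above south-west. At 7.50 min the north-west flask holds 52.1% as homo dimer, beside 17.6% substrate and 5.35% other conformer. The apparent σ of 7.81 stands below the 10.3 of the two rate constants, isomer of the product over target. With the ratio of the constants, that north-west composition gives a moment share of 24.2%, against 8.85% at an equal charge. The neighbour of east charged with 1.50 equiv of reagent ends at 12.3% substrate and 4.66% other conformer, a moment share of 20.4% by the same ratio, and its accumulated share is 19.6%.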